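All runs stem from a simulated flask with constants of no real substance, and the scatter is random.

At the earliest readings, 1.00 h in blue and 2.50 h in teal, Ez and Aj already stand within the scatter of their last readings, so the examination concerns end states.

all flasks: Uj 0.20 M; Aj 0.20 M
- teal: Dw 0.12 M; Xo 0.14 mM; run made earlier
- blue: Dw 0.12 M; Xo 0.21 mM; run made earlier
- ochre: Dw 0.18 M; Xo 0.28 mM; run made earlier
- flask: Dw 0.120 M; Xo 0.28 mM; time 15 h

| run | time / h | Ez / % | Aj / % |
|---|---|---|---|
| teal | 2.50 | 18.1 | 38.2 |
| teal | 5.00 | 17.7 | 37.0 |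
| teal | 8.00 | 18.0 | 38.6 |
| teal | 10.0 | 17.9 | 38.8 |
| teal | 12.0 | 18.9 | 38.7 |
| teal | 15.0 | 17.3 | 39.8 |
| teal | 20.0 | 17.8 | 37.9 |
| blue | 1.00 | 18.2 | 38.2 |
| blue | 3.00 | 15.6 | 37.7 |
| blue | 5.00 | 18.9 | 37.7 |
| blue | 8.00 | 17.4 | 37.5 |
| blue | 10.0 | 18.6 | 39.0 |
| blue | 15.0 | 19.0 | 36.0 |
| blue | 20.0 | 18.8 | 39.6 |
| ochre | 1.50 | 25.3 | 33.8 |
| ochre | 5.00 | 26.3 | 33.3 |
| ochre | 8.00 | 25.0 | 30.9 |
| ochre | 12.0 | 26.8 | 32.8 |
| ochre | 20.0 | 25.3 | 29.5 |

(each reading ± 1 percentage point)

- Xo is single-handed; Uj and Aj are mirror images of each other, charged as a racemate, each of them at the stated concentration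
- the reaction counts as stopped when no species that holds the Uj and Aj together changes by six tenths of a point or more over the second half of the time

* the state of affairs at 15 h: stopped, and by what, or still going (no working catalyst is left / Dw has run out first / it is still moving / forward and back rates have come level / all of Uj has reacted)
* the Ez standing at 15 h, as a percentage of the Uj and Aj together charged
* the Aj standing at 15 h, as a percentage of the Uj and Aj together charged

What ended teal? Its means are Ez 18.0% and Aj 38.4%, so 29.6% of the substrate has reacted. At one Dw per substrate, c(Dw) allows 30.0%. Ochre allows 45.0% and shows 43.7%. I read Dw as the limiting reagent.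

How is the reacted share split? Work with the fraction left. If each enantiomer is consumed in proportion to its own concentration, with a common factor for Dw and Xo, that factor cancels however it runs down. Counting Uj lost as Ez, teal's readings give 1.69: this is s, the selectivity factor of this kinetic resolution, the logarithm of the fraction of Uj left over the logarithm of the fraction of Aj left. Ochre, further along, reads 1.63.

But the flask has twice teal's Xo? Neither the Dw count nor s contains c(Xo). If the rate follows c(Xo), blue's flatness at 1.00 h becomes 0.750 h here, well before 15 h. The flask has teal's c(Dw) and c(Uj), so for the flask I commit to teal's means.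

The forecast says Dw has run out first, with Ez 18.1% and Aj 38.1%, on the ground that “The plateau therefore scales with Dw, not with catalyst.” My Aj stands 0.30 percentage points higher.

The flask's result is this: Dw has run out first, with Ez 18.1% and Aj 38.3%, and at 15.0 h Dw stands at 0% of its charge, less than the 77% of its charge that Aj keeps.

    Dw + Xo → Dw.Xo (k = 0.0630 L mol⁻¹ min⁻¹)
    Dw + Xo + Aj → Xo + Ty (k = 4000 L² mol⁻² min⁻¹)
    Dw → Ky (k = 0.00300 min⁻¹)
    Dw + Xo + Uj → Xo + Ez (k = 6700 L² mol⁻² min⁻¹)

The flask's fractions left give s = 1.69. A neighbouring flask charged with 0.072 M of Dw keeps 86% of its Aj; raised to the power 1.69, that gives 77.5% for Uj, and the neighbour keeps 78% of its Uj.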